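**Retrosynthetic overview**
1. Numbering (germacranolide): ring C1–C10, oxirane C1–O–C10, C4=C5, lactone O on C6, C11/C12/C13 on C7, OAc on C8, C14 = CH2OAc on C10, C15 = CHO on C4; the target is read as (1R,6R,7R,8S,10R,4E), with a trans-fused lactone and a ring-cis epoxide.
2. Target ⇐ end game (acetylation at C8/C14, MnO2 oxidation of C15, desilylation, α-methylenation at C11) ⇐ tricyclic tris-silyl epoxy lactone.
3. Epoxy lactone ⇐ monocyclic seco diphenylsulfonium ketone: an intramolecular sulfonium ylide epoxidation forms C1–C10 and closes the ten-membered carbocycle and the oxirane together (ring order: lactone first, then carbocycle + oxirane).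
4. Enabling feature: C1–C10 is at once the C–C bond of the oxirane and a bond of the ten-membered ring, and C10 is fully substituted and flanked by the C14 oxygen (retron of ylide carbon + α-oxy ketone); the trans-fused γ-lactone on C6–C7 and the C4=C5 bond with C3 and C6 cis fold the C1…C10 chain.
5. Seco ketone ⇐ C8–C9 Felkin Mukaiyama aldol with silyloxyacetone, C4=C5 Wittig with a formyl ylide, C7–C8 trans conjugate addition of lithiodithiane to (S)-5-(hydroxymethyl)furan-2(5H)-one (C6 from the chiral pool).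

Key step: step 16

Remark: TBS = tert-butyldimethylsilyl, TBDPS = tert-butyldiphenylsilyl; C-locants in comments are those of the target; the SMILES are definitive for configuration; compounds 1, 3, 8 and 18 are taken as commercial.

Step 1
Reactants: 1 (S)-5-(hydroxymethyl)furan-2(5H)-one
Product: 2 (S)-5-(TBDPS-oxymethyl)furan-2(5H)-one
Conditions: TBDPSCl, imidazole, CH2Cl2, 0 °C → rt
Reagents that add atoms: tert-butyl(chloro)diphenylsilane, CC(C)(C)[Si](Cl)(c1ccccc1)c1ccccc1
Why: Imidazole-promoted silylation of a primary alcohol; the chiral-pool centre (future C6) is untouched.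

Step 2
Reactants: 2 (S)-5-(TBDPS-oxymethyl)furan-2(5H)-one; 3 1,3-dithiane
Product: 5 (4S,5S)-5-(TBDPS-oxymethyl)-4-(1,3-dithian-2-yl)oxolan-2-one, via 2-lithio-1,3-dithiane 4 (not isolated)
Conditions: 3, n-BuLi, THF, −30 °C; HMPA, then 2, −78 °C; AcOH quench
Reagents that add atoms: n-butyllithium, [Li]CCCC (lithium of 4 only)
Why: Conjugate addition of a Corey–Seebach formyl anion equivalent (HMPA steers it to 1,4-addition); attack anti to the silyloxymethyl group of the planar butenolide sets C7 trans to C6.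

Step 3
Reactants: 5 (4S,5S)-5-(TBDPS-oxymethyl)-4-(1,3-dithian-2-yl)oxolan-2-one
Product: 6 (4S,5S)-4-(1,3-dithian-2-yl)-5-(hydroxymethyl)oxolan-2-one
Conditions: Bu4NF, AcOH, THF, 0 °C → rt
Reagents that add atoms: none
Why: Fluoride cleavage of the silyl ether, buffered with AcOH so that the lactone is not opened.

Step 4
Reactants: 6 (4S,5S)-4-(1,3-dithian-2-yl)-5-(hydroxymethyl)oxolan-2-one
Product: 7 (2S,3S)-3-(1,3-dithian-2-yl)-5-oxooxolane-2-carbaldehyde
Conditions: SO3·pyridine, DMSO, i-Pr2NEt, CH2Cl2, 0 °C; used crude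
Reagents that add atoms: none
Why: Parikh–Doering oxidation tolerates the dithiane and is mild enough to limit epimerisation of the α-oxy aldehyde.

Step 5
Reactants: 8 (but-3-en-1-yl)triphenylphosphonium bromide
Product: 10 2-(triphenyl-λ5-phosphanylidene)pent-4-enal, via but-3-enylidenetriphenylphosphorane 9 (not isolated)
Conditions: KOt-Bu, THF, 0 °C; then HCO2Et, 0 °C → rt
Reagents that add atoms: ethyl formate, CCOC=O
Why: C-formylation of a phosphorus ylide with a formate ester, followed by proton loss, should give the stabilised α-formyl ylide.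

Step 6
Reactants: 7 (2S,3S)-3-(1,3-dithian-2-yl)-5-oxooxolane-2-carbaldehyde; 10 2-(triphenyl-λ5-phosphanylidene)pent-4-enal
Product: 11 (2E)-2-{[(2R,3S)-3-(1,3-dithian-2-yl)-5-oxooxolan-2-yl]methylidene}pent-4-enal
Conditions: toluene, 70 °C
Reagents that add atoms: none
Why: Wittig olefination with a stabilised α-branched formyl ylide should give the trisubstituted enal with C6 trans to CHO (4E), the geometry of the target.

Step 7
Reactants: 11 (2E)-2-{[(2R,3S)-3-(1,3-dithian-2-yl)-5-oxooxolan-2-yl]methylidene}pent-4-enal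
Product: 12 (4S,5R)-4-(1,3-dithian-2-yl)-5-[(1E)-2-(hydroxymethyl)penta-1,4-dien-1-yl]oxolan-2-one
Conditions: NaBH4, CeCl3·7H2O, MeOH, −40 °C
Reagents that add atoms: none
Why: Luche reduction gives 1,2-reduction of the enal and leaves the lactone and both alkenes alone.

Step 8
Reactants: 12 (4S,5R)-4-(1,3-dithian-2-yl)-5-[(1E)-2-(hydroxymethyl)penta-1,4-dien-1-yl]oxolan-2-one
Product: 13 (4S,5R)-4-(1,3-dithian-2-yl)-5-[(1E)-2-(TBS-oxymethyl)penta-1,4-dien-1-yl]oxolan-2-one
Conditions: TBSCl, imidazole, CH2Cl2, rt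
Reagents that add atoms: tert-butyl(chloro)dimethylsilane, CC(C)(C)[Si](C)(C)Cl
Why: Silylation of the primary allylic alcohol (C15) keeps C15 non-electrophilic up to the end game.

Step 9
Reactants: 13 (4S,5R)-4-(1,3-dithian-2-yl)-5-[(1E)-2-(TBS-oxymethyl)penta-1,4-dien-1-yl]oxolan-2-one
Product: 15 (4S,5R)-4-(1,3-dithian-2-yl)-5-[(1E)-5-hydroxy-2-(TBS-oxymethyl)pent-1-en-1-yl]oxolan-2-one, via B-alkyl-9-BBN 14 (not isolated)
Conditions: 9-BBN, THF, 0 °C → rt; then NaBO3·4H2O, H2O, rt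
Reagents that add atoms: 9-borabicyclo[3.3.1]nonane, B1C2CCCC1CCC2 (boron and cyclooctanediyl of 14 only); sodium perborate, B(=O)O[O-].[Na+] (oxygen of the C1 hydroxyl)
Why: Hydroboration–oxidation in which 9-BBN selects the monosubstituted alkene over the trisubstituted one and places boron on the terminal carbon (C1); perborate is mild towards lactone and dithiane.

Step 10
Reactants: 15 (4S,5R)-4-(1,3-dithian-2-yl)-5-[(1E)-5-hydroxy-2-(TBS-oxymethyl)pent-1-en-1-yl]oxolan-2-one
Product: 16 (4S,5R)-4-(1,3-dithian-2-yl)-5-[(1E)-5-iodo-2-(TBS-oxymethyl)pent-1-en-1-yl]oxolan-2-one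
Conditions: I2, PPh3, imidazole, CH2Cl2, 0 °C
Reagents that add atoms: iodine, II
Why: Appel-type iodination of a primary alcohol under neutral conditions.

Step 11
Reactants: 16 (4S,5R)-4-(1,3-dithian-2-yl)-5-[(1E)-5-iodo-2-(TBS-oxymethyl)pent-1-en-1-yl]oxolan-2-one
Product: 17 (2R,3S)-2-[(1E)-5-iodo-2-(TBS-oxymethyl)pent-1-en-1-yl]-5-oxooxolane-3-carbaldehyde
Conditions: MeI, CaCO3, MeCN/H2O 9:1, 40 °C
Reagents that add atoms: water, O
Why: Dithiane hydrolysis through S-methylation unmasks the C8 aldehyde near neutrality; the trans arrangement at C7 is the thermodynamic one.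

Step 12
Reactants: 18 1-(TBS-oxy)propan-2-one
Product: 20 tert-butyl(dimethyl){[2-(trimethylsilyloxy)prop-2-en-1-yl]oxy}silane, via ketone lithium enolate 19 (not isolated)
Conditions: LiN(i-Pr)2, THF, −78 °C; then Me3SiCl, −78 → 0 °C; used directly
Reagents that add atoms: lithium diisopropylamide, [Li]N(C(C)C)C(C)C (lithium of 19 only); chlorotrimethylsilane, C[Si](C)(C)Cl
Why: Kinetic deprotonation of the methyl ketone on the methyl side, away from the α-silyloxy carbon, followed by O-silylation.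

Step 13
Reactants: 17 (2R,3S)-2-[(1E)-5-iodo-2-(TBS-oxymethyl)pent-1-en-1-yl]-5-oxooxolane-3-carbaldehyde; 20 tert-butyl(dimethyl){[2-(trimethylsilyloxy)prop-2-en-1-yl]oxy}silane
Product: 21 (4R,5R)-4-[(1S)-1-hydroxy-3-oxo-4-(TBS-oxy)butyl]-5-[(1E)-5-iodo-2-(TBS-oxymethyl)pent-1-en-1-yl]oxolan-2-one
Conditions: BF3·OEt2, CH2Cl2, −78 °C
Reagents that add atoms: none
Why: Mukaiyama aldol through an open transition state: Felkin–Anh attack anti to the C7–C6 bond (C6 is the larger, more electron-poor α-substituent and this keeps the carbonyl oxygen away from the lactone oxygen) places O8 syn to C11 and sets 8S.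

Step 14
Reactants: 21 (4R,5R)-4-[(1S)-1-hydroxy-3-oxo-4-(TBS-oxy)butyl]-5-[(1E)-5-iodo-2-(TBS-oxymethyl)pent-1-en-1-yl]oxolan-2-one
Product: 22 (4S,5R)-4-[(1S)-3-oxo-1,4-bis(TBS-oxy)butyl]-5-[(1E)-5-iodo-2-(TBS-oxymethyl)pent-1-en-1-yl]oxolan-2-one
Conditions: TBSOTf, 2,6-lutidine, CH2Cl2, −78 °C
Reagents that add atoms: tert-butyldimethylsilyl trifluoromethanesulfonate, CC(C)(C)[Si](C)(C)OS(=O)(=O)C(F)(F)F
Why: Silylation of the secondary C8 alcohol gives a β-silyloxy ketone, which resists base-induced β-elimination far better than a β-acetoxy ketone would.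

Step 15
Reactants: 22 (4S,5R)-4-[(1S)-3-oxo-1,4-bis(TBS-oxy)butyl]-5-[(1E)-5-iodo-2-(TBS-oxymethyl)pent-1-en-1-yl]oxolan-2-one
Product: 23 [(4E)-4-(TBS-oxymethyl)-5-{(2R,3S)-3-[(1S)-3-oxo-1,4-bis(TBS-oxy)butyl]-5-oxooxolan-2-yl}pent-4-en-1-yl]diphenylsulfonium tetrafluoroborate
Conditions: Ph2S (5 equiv), AgBF4, CH2Cl2, 0 °C → rt, dark
Reagents that add atoms: diphenyl sulfide, c1ccc(Sc2ccccc2)cc1; silver tetrafluoroborate, [Ag+].F[B-](F)(F)F
Why: Silver-assisted S-alkylation of diphenyl sulfide by a primary iodide, the standard route to alkyldiphenylsulfonium tetrafluoroborates; Ph2S leaves C1 as the only α-CH of the salt.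

Step 16
Reactants: 23 [(4E)-4-(TBS-oxymethyl)-5-{(2R,3S)-3-[(1S)-3-oxo-1,4-bis(TBS-oxy)butyl]-5-oxooxolan-2-yl}pent-4-en-1-yl]diphenylsulfonium tetrafluoroborate
Product: 26 (1R,6R,7S,8S,10R,4E)-8,14,15-tris(TBS-oxy)-1,10-epoxy-13-norgermacr-4-en-12,6-olide, via sulfonium ylide 24 (not isolated), via betaine 25 (not isolated)
Conditions: KN(SiMe3)2 (1.2 equiv), THF, −78 °C, slow addition of 23 by syringe pump (final 1 mM), then −78 → −20 °C
Reagents that add atoms: none
Why: Proposed new method: KN(SiMe3)2 removes the C1–H next to the diphenylsulfonium group (the only α-CH of the salt and the most acidic C–H of 23), the non-stabilised ylide 24 adds irreversibly to the C10 ketone, which its α-silyloxymethyl group activates, and the alkoxide of betaine 25 displaces Ph2S from C1 in an anti-periplanar SN2 step; the closest known reaction type is the intramolecular Corey–Chaykovsky epoxidation of keto sulfonium salts, established for five- to seven-membered rings, and the extension to a ten-membered ring is defended by known carbanion macrocyclisations to germacrane rings and by the two turn elements of 23 (trans-lactone, C4=C5 with C3 and C6 cis). The ten-membered carbocycle closes by 10-exo-trig attack of C1 on C10 (the C1–C10 bond) and the oxirane closes by 3-exo-tet attack of the C10 oxygen on C1 with inversion at C1. C10 should be set by attack on the ketone face anti to the C8 silyloxy group (polar 1,3-anti model in the folded chain), which gives 10R; C1 is set in the same C–C bond-forming event, because the strain of the ten-membered transition state should favour the betaine with C2 and C9 gauche, which closes to the ring-cis (1R) epoxide. The step needs chemoselectivity for the ketone and ring closure over oligomerisation: C15 is held at the alcohol level as a silyl ether, the α-methylene group is not yet present, the lactone carbonyl is far less electrophilic and would demand an eight- or nine-membered closure, and slow addition to 1 mM keeps the reaction intramolecular.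

Step 17
Reactants: 26 (1R,6R,7S,8S,10R,4E)-8,14,15-tris(TBS-oxy)-1,10-epoxy-13-norgermacr-4-en-12,6-olide
Product: 30 (1R,6R,7S,8S,10R,4E)-8,14,15-tris(TBS-oxy)-1,10-epoxygermacra-4,11(13)-dien-12,6-olide, via lactone lithium enolate 27 (not isolated), via Mannich base 28 (not isolated), via methiodide 29 (not isolated)
Conditions: LiN(i-Pr)2, THF, −78 °C; CH2=NMe2+ I−, −78 °C → rt; MeI, MeOH, rt; aq NaHCO3, EtOAc, rt
Reagents that add atoms: lithium diisopropylamide, [Li]N(C(C)C)C(C)C (lithium of 27 only); Eschenmoser's salt, C=[N+](C)C.[I-]; iodomethane, CI (N-methyl of 29 only)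
Why: Standard α-methylenation of a γ-butyrolactone (enolate Mannich reaction, N-methylation, E1cB elimination); the C11 configuration of 28 is of no consequence.

Step 18
Reactants: 30 (1R,6R,7S,8S,10R,4E)-8,14,15-tris(TBS-oxy)-1,10-epoxygermacra-4,11(13)-dien-12,6-olide
Product: 31 (1R,6R,7R,8S,10R,4E)-1,10-epoxy-8,14,15-trihydroxygermacra-4,11(13)-dien-12,6-olide
Conditions: HF·pyridine, excess pyridine, THF, 0 °C → rt
Reagents that add atoms: none
Why: Buffered HF·pyridine cleaves all three TBS ethers under conditions that are known to spare trisubstituted epoxides and that avoid the alkoxide chemistry (oxa-Michael addition, translactonisation) of basic fluoride.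

Step 19
Reactants: 31 (1R,6R,7R,8S,10R,4E)-1,10-epoxy-8,14,15-trihydroxygermacra-4,11(13)-dien-12,6-olide
Product: 32 (1R,6R,7R,8S,10R,4E)-1,10-epoxy-8,14-dihydroxy-15-oxogermacra-4,11(13)-dien-12,6-olide
Conditions: MnO2 (activated, excess), CH2Cl2, rt
Reagents that add atoms: none
Why: MnO2 oxidises only the allylic C15 alcohol to the enal with retention of the C4=C5 geometry; the C14 and C8 alcohols are not allylic.

Step 20
Reactants: 32 (1R,6R,7R,8S,10R,4E)-1,10-epoxy-8,14-dihydroxy-15-oxogermacra-4,11(13)-dien-12,6-olide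
Product: 33 (1R,6R,7R,8S,10R,4E)-8,14-diacetoxy-1,10-epoxy-15-oxogermacra-4,11(13)-dien-12,6-olide (CNP0211286.1)
Conditions: Ac2O, pyridine, DMAP (cat.), CH2Cl2, 0 °C → rt
Reagents that add atoms: acetic anhydride, CC(=O)OC(C)=O
Why: DMAP-catalysed acetylation of the C8 and C14 hydroxyls completes the target.

**Compound list**
1 | (S)-5-(hydroxymethyl)furan-2(5H)-one | O=C1C=C[C@@H](CO)O1 | starting material
2 | (S)-5-(TBDPS-oxymethyl)furan-2(5H)-one | O=C1C=C[C@@H](CO[Si](c2ccccc2)(c2ccccc2)C(C)(C)C)O1 | intermediate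
3 | 1,3-dithiane | C1CSCSC1 | starting material
4 | 2-lithio-1,3-dithiane | [Li]C1SCCCS1 | intermediate
5 | (4S,5S)-5-(TBDPS-oxymethyl)-4-(1,3-dithian-2-yl)oxolan-2-one | O=C1C[C@H](C2SCCCS2)[C@@H](CO[Si](c2ccccc2)(c2ccccc2)C(C)(C)C)O1 | intermediate
6 | (4S,5S)-4-(1,3-dithian-2-yl)-5-(hydroxymethyl)oxolan-2-one | O=C1C[C@H](C2SCCCS2)[C@@H](CO)O1 | intermediate
7 | (2S,3S)-3-(1,3-dithian-2-yl)-5-oxooxolane-2-carbaldehyde | O=C1C[C@H](C2SCCCS2)[C@@H](C=O)O1 | intermediate
8 | (but-3-en-1-yl)triphenylphosphonium bromide | C=CCC[P+](c1ccccc1)(c1ccccc1)c1ccccc1.[Br-] | starting material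
9 | but-3-enylidenetriphenylphosphorane | C=CCC=P(c1ccccc1)(c1ccccc1)c1ccccc1 | intermediate
10 | 2-(triphenyl-λ5-phosphanylidene)pent-4-enal | O=CC(CC=C)=P(c1ccccc1)(c1ccccc1)c1ccccc1 | intermediate
11 | (2E)-2-{[(2R,3S)-3-(1,3-dithian-2-yl)-5-oxooxolan-2-yl]methylidene}pent-4-enal | O=C1C[C@H](C2SCCCS2)[C@@H](/C=C(/C=O)CC=C)O1 | intermediate
12 | (4S,5R)-4-(1,3-dithian-2-yl)-5-[(1E)-2-(hydroxymethyl)penta-1,4-dien-1-yl]oxolan-2-one | O=C1C[C@H](C2SCCCS2)[C@@H](/C=C(/CO)CC=C)O1 | intermediate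
13 | (4S,5R)-4-(1,3-dithian-2-yl)-5-[(1E)-2-(TBS-oxymethyl)penta-1,4-dien-1-yl]oxolan-2-one | O=C1C[C@H](C2SCCCS2)[C@@H](/C=C(/CO[Si](C)(C)C(C)(C)C)CC=C)O1 | intermediate
14 | B-alkyl-9-BBN adduct of 13 (boron on C1) | O=C1C[C@H](C2SCCCS2)[C@@H](/C=C(/CO[Si](C)(C)C(C)(C)C)CCCB2C3CCCC2CCC3)O1 | intermediate
15 | (4S,5R)-4-(1,3-dithian-2-yl)-5-[(1E)-5-hydroxy-2-(TBS-oxymethyl)pent-1-en-1-yl]oxolan-2-one | O=C1C[C@H](C2SCCCS2)[C@@H](/C=C(/CO[Si](C)(C)C(C)(C)C)CCCO)O1 | intermediate
16 | (4S,5R)-4-(1,3-dithian-2-yl)-5-[(1E)-5-iodo-2-(TBS-oxymethyl)pent-1-en-1-yl]oxolan-2-one | O=C1C[C@H](C2SCCCS2)[C@@H](/C=C(/CO[Si](C)(C)C(C)(C)C)CCCI)O1 | intermediate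
17 | (2R,3S)-2-[(1E)-5-iodo-2-(TBS-oxymethyl)pent-1-en-1-yl]-5-oxooxolane-3-carbaldehyde | O=C1C[C@H](C=O)[C@@H](/C=C(/CO[Si](C)(C)C(C)(C)C)CCCI)O1 | intermediate
18 | 1-(TBS-oxy)propan-2-one | CC(=O)CO[Si](C)(C)C(C)(C)C | starting material
19 | lithium enolate of 18 (methyl side) | [Li]OC(=C)CO[Si](C)(C)C(C)(C)C | intermediate
20 | tert-butyl(dimethyl){[2-(trimethylsilyloxy)prop-2-en-1-yl]oxy}silane | C=C(O[Si](C)(C)C)CO[Si](C)(C)C(C)(C)C | intermediate
21 | (4R,5R)-4-[(1S)-1-hydroxy-3-oxo-4-(TBS-oxy)butyl]-5-[(1E)-5-iodo-2-(TBS-oxymethyl)pent-1-en-1-yl]oxolan-2-one | O=C1C[C@H]([C@@H](O)CC(=O)CO[Si](C)(C)C(C)(C)C)[C@@H](/C=C(/CO[Si](C)(C)C(C)(C)C)CCCI)O1 | intermediate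
22 | (4S,5R)-4-[(1S)-3-oxo-1,4-bis(TBS-oxy)butyl]-5-[(1E)-5-iodo-2-(TBS-oxymethyl)pent-1-en-1-yl]oxolan-2-one | O=C1C[C@H]([C@@H](O[Si](C)(C)C(C)(C)C)CC(=O)CO[Si](C)(C)C(C)(C)C)[C@@H](/C=C(/CO[Si](C)(C)C(C)(C)C)CCCI)O1 | intermediate
23 | [(4E)-4-(TBS-oxymethyl)-5-{(2R,3S)-3-[(1S)-3-oxo-1,4-bis(TBS-oxy)butyl]-5-oxooxolan-2-yl}pent-4-en-1-yl]diphenylsulfonium tetrafluoroborate | O=C1C[C@H]([C@@H](O[Si](C)(C)C(C)(C)C)CC(=O)CO[Si](C)(C)C(C)(C)C)[C@@H](/C=C(/CO[Si](C)(C)C(C)(C)C)CCC[S+](c2ccccc2)c2ccccc2)O1.F[B-](F)(F)F | intermediate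
24 | sulfonium ylide of 23 (carbanion at C1) | O=C1C[C@H]([C@@H](O[Si](C)(C)C(C)(C)C)CC(=O)CO[Si](C)(C)C(C)(C)C)[C@@H](/C=C(/CO[Si](C)(C)C(C)(C)C)CC[CH-][S+](c2ccccc2)c2ccccc2)O1 | intermediate
25 | macrocyclic betaine (C1 diphenylsulfonium, C10 alkoxide; C1–C10 bond formed) | C1C(=O)O[C@@H]2/C=C(/CO[Si](C)(C)C(C)(C)C)CC[C@H]([S+](c3ccccc3)c3ccccc3)[C@]([O-])(CO[Si](C)(C)C(C)(C)C)C[C@H](O[Si](C)(C)C(C)(C)C)[C@@H]12 | intermediate
26 | (1R,6R,7S,8S,10R,4E)-8,14,15-tris(TBS-oxy)-1,10-epoxy-13-norgermacr-4-en-12,6-olide | C1C(=O)O[C@@H]2/C=C(/CO[Si](C)(C)C(C)(C)C)CC[C@H]3O[C@@]3(CO[Si](C)(C)C(C)(C)C)C[C@H](O[Si](C)(C)C(C)(C)C)[C@@H]12 | intermediate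
27 | lithium enolate of lactone 26 (C11=C12–OLi) | C1=C(O[Li])O[C@@H]2/C=C(/CO[Si](C)(C)C(C)(C)C)CC[C@H]3O[C@@]3(CO[Si](C)(C)C(C)(C)C)C[C@H](O[Si](C)(C)C(C)(C)C)[C@@H]12 | intermediate
28 | Mannich base: 11-(dimethylaminomethyl) derivative of 26 (C11 configuration not controlled) | CN(C)CC1C(=O)O[C@@H]2/C=C(/CO[Si](C)(C)C(C)(C)C)CC[C@H]3O[C@@]3(CO[Si](C)(C)C(C)(C)C)C[C@H](O[Si](C)(C)C(C)(C)C)[C@@H]12 | intermediate
29 | methiodide of 28 (11-trimethylammoniomethyl iodide) | C[N+](C)(C)CC1C(=O)O[C@@H]2/C=C(/CO[Si](C)(C)C(C)(C)C)CC[C@H]3O[C@@]3(CO[Si](C)(C)C(C)(C)C)C[C@H](O[Si](C)(C)C(C)(C)C)[C@@H]12.[I-] | intermediate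
30 | (1R,6R,7S,8S,10R,4E)-8,14,15-tris(TBS-oxy)-1,10-epoxygermacra-4,11(13)-dien-12,6-olide | C=C1C(=O)O[C@@H]2/C=C(/CO[Si](C)(C)C(C)(C)C)CC[C@H]3O[C@@]3(CO[Si](C)(C)C(C)(C)C)C[C@H](O[Si](C)(C)C(C)(C)C)[C@@H]12 | intermediate
31 | (1R,6R,7R,8S,10R,4E)-1,10-epoxy-8,14,15-trihydroxygermacra-4,11(13)-dien-12,6-olide | C=C1C(=O)O[C@@H]2/C=C(/CO)CC[C@H]3O[C@@]3(CO)C[C@H](O)[C@@H]12 | intermediate
32 | (1R,6R,7R,8S,10R,4E)-1,10-epoxy-8,14-dihydroxy-15-oxogermacra-4,11(13)-dien-12,6-olide | C=C1C(=O)O[C@@H]2/C=C(/C=O)CC[C@H]3O[C@@]3(CO)C[C@H](O)[C@@H]12 | intermediate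
33 | (1R,6R,7R,8S,10R,4E)-8,14-diacetoxy-1,10-epoxy-15-oxogermacra-4,11(13)-dien-12,6-olide (CNP0211286.1) | C=C1C(=O)O[C@@H]2/C=C(/C=O)CC[C@H]3O[C@@]3(COC(C)=O)C[C@H](OC(C)=O)[C@@H]12 | target

**Step count**
Total: 20 steps. Longest linear sequence: 18 steps from 1 (steps 1–4, 6–11, 13–20); steps 5 and 12 prepare the two side reagents.

**Steps most likely to fail**

Step 16 (proposed new method). The ring closure may lose to intermolecular ylide–ketone addition (oligomerisation) or to proton transfer from C9 or C14 to the ylide (enolisation instead of addition). It may also proceed through the wrong diastereomeric betaine, by attack on the other ketone face or with C2 and C9 anti. The fallback keeps the C1–C10 closure but uses carbonyl olefination followed by epoxidation. It sets out from iodide 22: PPh3 in MeCN at 70 °C should give the phosphonium iodide F1. Slow addition of F1 to KN(SiMe3)2 in THF (1 mM, −78 → 0 °C) should close the ring by intramolecular Wittig reaction to the cyclodecadiene F2, with the ring-cis C1=C10 bond favoured by the medium ring. mCPBA (NaHCO3, CH2Cl2, 0 °C) should then epoxidise C1=C10 in preference to C4=C5, which is deactivated by two allylic oxygens (C6–O and C15–O). Attack from the outer face of the ring would give the ring-cis epoxide, and the route is rejoined at 26.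

Step 13. Facial selectivity at the C8 aldehyde may be poor, because the polar effect of the C6 lactone oxygen can oppose the Felkin preference, and C7 may epimerise before addition. The fallback replaces substrate control in an open transition state by reagent control in a closed one. It sets out from ketone 18 and aldehyde 17: Ipc2BCl and Et3N in Et2O at 0 °C should enolise 18 on the methyl side to the diisopinocampheylboron enolate F3. Addition of 17 at −78 °C and oxidative work-up (H2O2, pH 7 buffer, MeOH) should give the aldol through a chair transition state in which the boron ligands choose the aldehyde face. The antipode of Ipc2BCl that is matched with the Felkin sense would be identified in a trial with both. The route is rejoined at 21.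

Step 15. The silver-activated C1 may be captured by the internal C15 silyl ether oxygen or by the C4=C5 π bond (cyclisation) instead of by the weakly nucleophilic Ph2S. The fallback builds the sulfonium centre in the opposite order, sulfur first and then S-arylation, without silver. It sets out from iodide 22: PhSNa in DMF at 0 °C should give the phenyl sulfide F4 by SN2 displacement. Copper-catalysed S-arylation with diphenyliodonium triflate (Cu(OBz)2 cat., chlorobenzene, 110 °C) should give the sulfonium triflate F5. F5 is used in step 16 in place of 23 and rejoins the route at ylide 24.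

**Further compounds**
F1 | step 16 | phosphonium iodide: 22 with the iodide at C1 replaced by Ph3P+ (iodide counter-ion) | O=C1C[C@H]([C@@H](O[Si](C)(C)C(C)(C)C)CC(=O)CO[Si](C)(C)C(C)(C)C)[C@@H](/C=C(/CO[Si](C)(C)C(C)(C)C)CCC[P+](c2ccccc2)(c2ccccc2)c2ccccc2)O1.[I-]
F2 | step 16 | cyclodecadiene: (6R,7S,8S,1(10)E,4E)-8,14,15-tris(TBS-oxy)-13-norgermacra-1(10),4-dien-12,6-olide | C1C(=O)O[C@@H]2/C=C(/CO[Si](C)(C)C(C)(C)C)CC/C=C(/CO[Si](C)(C)C(C)(C)C)C[C@H](O[Si](C)(C)C(C)(C)C)[C@@H]12
F3 | step 13 | boron enolate: 3-(TBS-oxy)prop-1-en-2-yl diisopinocampheylborinate from Ipc2BCl (one enantiomer; Ipc stereocentres left unspecified in the SMILES) | C=C(CO[Si](C)(C)C(C)(C)C)OB(C1CC2CC(C1C)C2(C)C)C1CC2CC(C1C)C2(C)C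
F4 | step 15 | phenyl sulfide: 22 with the iodide at C1 replaced by SPh | O=C1C[C@H]([C@@H](O[Si](C)(C)C(C)(C)C)CC(=O)CO[Si](C)(C)C(C)(C)C)[C@@H](/C=C(/CO[Si](C)(C)C(C)(C)C)CCCSc2ccccc2)O1
F5 | step 15 | sulfonium triflate: the cation of 23 with trifluoromethanesulfonate counter-ion | O=C1C[C@H]([C@@H](O[Si](C)(C)C(C)(C)C)CC(=O)CO[Si](C)(C)C(C)(C)C)[C@@H](/C=C(/CO[Si](C)(C)C(C)(C)C)CCC[S+](c2ccccc2)c2ccccc2)O1.[O-]S(=O)(=O)C(F)(F)F
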